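The route rests on the O1–C6 bond of the 1,2-dioxane, the bond between the distal peroxide oxygen and the methyl-bearing quaternary carbon. It is closed late by a 6-endo cycloperoxymercuration–demercuration of an open-chain (3S,4S)-homoallylic hydroperoxide whose E-trisubstituted C5=C6 alkene already carries the whole side chain. The step exploits two features of the ring: C6 is the tertiary, Markovnikov terminus of that alkene, and the C4 methyl stereocentre, 1,3 to C6, fixes through a chair transition state which alkene face the OOH group attacks, so alkene geometry becomes the C6 configuration. C4 comes from a catalytic ynone reduction and is relayed to C3, then to C6; C2′ is bought.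

Key step: step 11

Numbering: ring O1, O2, C3 (CH2CO2H), C4 (CH3), C5, C6 (CH3 and side chain); side chain C1′–C10′. Open-chain precursors keep C1–C6 of the future acid chain (C1 = carboxyl carbon).
Assumption: the (R,R)-TsDPEN ruthenium catalyst is taken to give the (R)-alcohol from the methyl ynone, as with other alkynyl methyl ketones; otherwise the enantiomeric catalyst is used.

Step 1
Reactants: 1 pent-3-yn-2-one
Product: 2 (2R)-pent-3-yn-2-ol
Conditions: Ru[(R,R)-TsDPEN](p-cymene) (0.5 mol %), iPrOH, 28 °C
Reagents that add atoms: none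
Why: Noyori asymmetric transfer hydrogenation, in which the alkynyl group takes the place of the unsaturated substituent in the six-membered hydride-transfer transition state, should set the carbinol centre (R); this is the centre that becomes C4.

Step 2
Reactants: 2 (2R)-pent-3-yn-2-ol
Product: 3 (2R)-pent-3-yn-2-yl methanesulfonate
Conditions: MsCl, Et3N, CH2Cl2, −78 to −20 °C
Reagents that add atoms: methanesulfonyl chloride CS(=O)(=O)Cl
Why: Sulfonylation of a secondary propargylic alcohol forms only the O–S bond, so the carbinol configuration is retained.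

Step 3
Reactants: 3 (2R)-pent-3-yn-2-yl methanesulfonate; 4 3-[(tert-butyldimethylsilyl)oxy]propanal
Product: 6 (3R,4S)-1-[(tert-butyldimethylsilyl)oxy]-4-methylhept-5-yn-3-ol, via allenylzinc 5 (not isolated)
Conditions: Pd(OAc)2 (5 mol %), PPh3 (5 mol %), Et2Zn (3 equiv), THF, −78 to −20 °C
Reagents that add atoms: diethylzinc CC[Zn]CC (ethylzinc unit of intermediate 5 only)
Why: Marshall propargylation: anti SN2′ oxidative addition of zerovalent palladium, transmetalation to the allenylzinc and a cyclic SE2′ addition to the aldehyde should transfer the mesylate chirality to C4 with net inversion and set C3 anti to the C4 methyl through the chair-like transition state.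

Step 4
Reactants: 6 (3R,4S)-1-[(tert-butyldimethylsilyl)oxy]-4-methylhept-5-yn-3-ol
Product: 8 (3R,4S,5E)-1-[(tert-butyldimethylsilyl)oxy]-6-iodo-4-methylhept-5-en-3-ol, via alkenylzirconocene 7 (not isolated)
Conditions: Cp2Zr(H)Cl (3 equiv), THF, rt to 50 °C; then I2, 0 °C
Reagents that add atoms: iodine II; zirconocene chloride hydride [H][Zr](Cl)(C1C=CC=C1)C1C=CC=C1 (zirconocene units of intermediate 7 only)
Why: Syn hydrozirconation of the internal alkyne should, after equilibration, place zirconium on the methyl-bearing carbon away from the branched C4, and iodinolysis with retention gives the (E)-2-iodoalkene; one equivalent of hydride is consumed by the hydroxyl.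

Step 5
Reactants: 9 (2S)-3-bromo-2-methylpropan-1-ol; 10 (7-bromoheptyl)benzene
Product: 12 (2R)-2-methyl-10-phenyldecan-1-ol, via Grignard reagent 11 (not isolated)
Conditions: 10, Mg, THF, reflux; then 9, Li2CuCl4 (3 mol %), THF, −78 °C to rt (2.5 equiv of 11)
Reagents that add atoms: magnesium [Mg] (in intermediate 11 only)
Why: Copper-catalysed Grignard cross-coupling (Kochi type) at the primary bromide leaves the bought stereocentre untouched; the first equivalent of 11 only deprotonates the hydroxyl, and the descriptor changes from S to R by the priority rules alone.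

Step 6
Reactants: 12 (2R)-2-methyl-10-phenyldecan-1-ol
Product: 13 [(9R)-10-iodo-9-methyldecyl]benzene
Conditions: I2, PPh3, imidazole, CH2Cl2, 0 °C to rt
Reagents that add atoms: iodine II
Why: Appel-type iodination of a primary alcohol proceeds at the CH2 carbon and does not touch the adjacent stereocentre.

Step 7
Reactants: 13 [(9R)-10-iodo-9-methyldecyl]benzene; 8 (3R,4S,5E)-1-[(tert-butyldimethylsilyl)oxy]-6-iodo-4-methylhept-5-en-3-ol
Product: 15 (3R,4S,5E,8R)-1-[(tert-butyldimethylsilyl)oxy]-4,6,8-trimethyl-16-phenylhexadec-5-en-3-ol, via alkylzinc iodide 14 (not isolated)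
Conditions: 13, Zn dust, LiCl, THF, 40 °C; then 8, Pd(OAc)2 (2 mol %), SPhos (4 mol %), THF, rt (2 equiv of 14)
Reagents that add atoms: zinc [Zn] (in intermediate 14 only)
Why: Negishi sp3–sp2 coupling of the alkylzinc iodide from direct zinc insertion should proceed with retention of the E geometry, and alkylzinc halides tolerate a free secondary hydroxyl when the palladium/biarylphosphine coupling is fast.

Step 8
Reactants: 16 2,3-dimethylbut-2-ene
Product: 17 2-hydroperoxy-2-methoxypropane
Conditions: O3, MeOH/CH2Cl2, −78 °C; N2 purge, warm to rt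
Reagents that add atoms: ozone [O-][O+]=O; methanol CO
Why: Criegee ozonolysis of the symmetrical alkene in methanol traps the carbonyl oxide as the α-methoxy hydroperoxide, a mono-protected hydrogen peroxide.

Step 9
Reactants: 15 (3R,4S,5E,8R)-1-[(tert-butyldimethylsilyl)oxy]-4,6,8-trimethyl-16-phenylhexadec-5-en-3-ol; 17 2-hydroperoxy-2-methoxypropane
Product: 19 tert-butyl{[(3S,4S,5E,8R)-3-[(2-methoxypropan-2-yl)peroxy]-4,6,8-trimethyl-16-phenylhexadec-5-en-1-yl]oxy}dimethylsilane, via triflate 18 (not isolated)
Conditions: Tf2O, 2,6-lutidine, CH2Cl2, −78 °C; then 17, KOtBu, THF, −78 to 0 °C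
Reagents that add atoms: trifluoromethanesulfonic anhydride O=S(=O)(OS(=O)(=O)C(F)(F)F)C(F)(F)F (triflyl group of intermediate 18 only)
Why: SN2 displacement of a secondary triflate by the anion of a mono-protected hydrogen peroxide is an established route to optically active secondary peroxides and should invert C3 from R to S, the low temperature and the weakly basic α-effect nucleophile disfavouring elimination.

Step 10
Reactants: 19 tert-butyl{[(3S,4S,5E,8R)-3-[(2-methoxypropan-2-yl)peroxy]-4,6,8-trimethyl-16-phenylhexadec-5-en-1-yl]oxy}dimethylsilane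
Product: 20 (3S,4S,5E,8R)-3-hydroperoxy-4,6,8-trimethyl-16-phenylhexadec-5-en-1-ol
Conditions: TsOH·H2O (10 mol %), MeOH, 0 °C to rt
Reagents that add atoms: none
Why: Acid-catalysed methanolysis should cleave the peroxyketal (as 2,2-dimethoxypropane) and the primary silyl ether in one operation without affecting the secondary alkyl hydroperoxide, the alkene or any stereocentre.

Step 11
Reactants: 20 (3S,4S,5E,8R)-3-hydroperoxy-4,6,8-trimethyl-16-phenylhexadec-5-en-1-ol
Product: 22 2-[(3S,4S,6R)-4,6-dimethyl-6-[(2R)-2-methyl-10-phenyldecyl]-1,2-dioxan-3-yl]ethan-1-ol, via organomercurial 21 (not isolated)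
Conditions: Hg(OAc)2 (1.1 equiv), CH2Cl2, 0 °C to rt; then aq NaOH, NaBH4, 0 °C
Reagents that add atoms: mercury diacetate CC(=O)O[Hg]OC(C)=O (acetoxymercurio group of intermediate 21 only)
Why: Hg(OAc)2 forms a mercurinium ion on the C5=C6 alkene and the hydroperoxide oxygen opens it anti at the tertiary, more electropositive C6 to give the 5-mercurio-1,2-dioxane 21, whose C–Hg bond is then replaced by C–H through the alkylmercury hydride radical chain set off by NaBH4, so that C5 ends as CH2. The closest known reaction type is the cycloperoxymercuration–hydridodemercuration of alkenyl hydroperoxides to 1,2-dioxolanes and 1,2-dioxanes. The 1,2-dioxane closes in the 6-endo-trig mode (O1–C6 bond) in preference to 5-exo attack at C5, which would place mercury on the tertiary carbon against the polarisation of the mercurinium ion. C6 is the only new stereocentre of 22 and is controlled by C4: in the chair transition state the C6 substituent cis to C4 on the alkene (the methyl group, fixed by the E geometry) must become axial, and only the chair with the C4 methyl equatorial avoids a syn-diaxial methyl/methyl (allylic 1,3) clash, so the side chain should end equatorial and cis to the C4 methyl, which is 6R, while C3 with its axial CH2CH2OH group is carried through unchanged. The step needs chemoselectivity for OOH over the primary OH (the hydroxyl could reach C6 only through a seven-membered ring or attack C5 against Markovnikov polarisation) and survival of the O–O bond in the reduction, which is helped by the ring radical at C5 being poorly aligned for epoxide-forming attack on O1.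

Step 12
Reactants: 22 2-[(3S,4S,6R)-4,6-dimethyl-6-[(2R)-2-methyl-10-phenyldecyl]-1,2-dioxan-3-yl]ethan-1-ol
Product: 23 2-[(3S,4S,6R)-4,6-dimethyl-6-[(2R)-2-methyl-10-phenyldecyl]-1,2-dioxan-3-yl]acetic acid
Conditions: TEMPO (20 mol %), PhI(OAc)2 (2.5 equiv), MeCN/H2O (1:1), rt
Reagents that add atoms: water O
Why: TEMPO/PhI(OAc)2 oxidation in aqueous acetonitrile takes the primary alcohol through the aldehyde hydrate to the acid under near-neutral conditions that should leave the dialkyl peroxide, the benzylic position and the stereocentres untouched.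

Compound list
1 | pent-3-yn-2-one | CC#CC(C)=O | starting material
2 | (2R)-pent-3-yn-2-ol | CC#C[C@@H](C)O | intermediate
3 | (2R)-pent-3-yn-2-yl methanesulfonate | CC#C[C@@H](C)OS(C)(=O)=O | intermediate
4 | 3-[(tert-butyldimethylsilyl)oxy]propanal | O=CCCO[Si](C)(C)C(C)(C)C | starting material
5 | ethyl[(aS)-penta-2,3-dien-2-yl]zinc (allenylzinc, not isolated) | CC([Zn]CC)=[C@@]=C(C)[H] | intermediate
6 | (3R,4S)-1-[(tert-butyldimethylsilyl)oxy]-4-methylhept-5-yn-3-ol | CC#C[C@H](C)[C@@H](CCO[Si](C)(C)C(C)(C)C)O | intermediate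
7 | (E)-alkenylzirconocene chloride from 6, zirconium on C6 trans to C4, hydroxyl held as its zirconocene alkoxide (not isolated) | C/C(=C\[C@H](C)[C@@H](CCO[Si](C)(C)C(C)(C)C)O[Zr](Cl)(C1C=CC=C1)C1C=CC=C1)[Zr](Cl)(C1C=CC=C1)C1C=CC=C1 | intermediate
8 | (3R,4S,5E)-1-[(tert-butyldimethylsilyl)oxy]-6-iodo-4-methylhept-5-en-3-ol | I/C(C)=C/[C@H](C)[C@@H](CCO[Si](C)(C)C(C)(C)C)O | intermediate
9 | (2S)-3-bromo-2-methylpropan-1-ol | C[C@H](CBr)CO | starting material
10 | (7-bromoheptyl)benzene | BrCCCCCCCc1ccccc1 | starting material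
11 | (7-phenylheptyl)magnesium bromide (not isolated) | Br[Mg]CCCCCCCc1ccccc1 | intermediate
12 | (2R)-2-methyl-10-phenyldecan-1-ol | C[C@H](CCCCCCCCc1ccccc1)CO | intermediate
13 | [(9R)-10-iodo-9-methyldecyl]benzene | C[C@H](CCCCCCCCc1ccccc1)CI | intermediate
14 | iodo[(2R)-2-methyl-10-phenyldecyl]zinc (not isolated) | C[C@H](CCCCCCCCc1ccccc1)C[Zn]I | intermediate
15 | (3R,4S,5E,8R)-1-[(tert-butyldimethylsilyl)oxy]-4,6,8-trimethyl-16-phenylhexadec-5-en-3-ol | C[C@H](CCCCCCCCc1ccccc1)C/C(C)=C/[C@H](C)[C@@H](CCO[Si](C)(C)C(C)(C)C)O | intermediate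
16 | 2,3-dimethylbut-2-ene | CC(C)=C(C)C | starting material
17 | 2-hydroperoxy-2-methoxypropane (2-methoxyprop-2-yl hydroperoxide) | COC(C)(C)OO | intermediate
18 | (3R,4S,5E,8R)-1-[(tert-butyldimethylsilyl)oxy]-4,6,8-trimethyl-16-phenylhexadec-5-en-3-yl trifluoromethanesulfonate (not isolated) | C[C@H](CCCCCCCCc1ccccc1)C/C(C)=C/[C@H](C)[C@@H](CCO[Si](C)(C)C(C)(C)C)OS(=O)(=O)C(F)(F)F | intermediate
19 | tert-butyl{[(3S,4S,5E,8R)-3-[(2-methoxypropan-2-yl)peroxy]-4,6,8-trimethyl-16-phenylhexadec-5-en-1-yl]oxy}dimethylsilane | C[C@H](CCCCCCCCc1ccccc1)C/C(C)=C/[C@H](C)[C@H](CCO[Si](C)(C)C(C)(C)C)OOC(C)(C)OC | intermediate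
20 | (3S,4S,5E,8R)-3-hydroperoxy-4,6,8-trimethyl-16-phenylhexadec-5-en-1-ol | C[C@H](CCCCCCCCc1ccccc1)C/C(C)=C/[C@H](C)[C@H](CCO)OO | intermediate
21 | (acetato)[(3S,4R,5S,6R)-3-(2-hydroxyethyl)-4,6-dimethyl-6-[(2R)-2-methyl-10-phenyldecyl]-1,2-dioxan-5-yl]mercury, mercury equatorial and anti to O1 (not isolated) | C[C@H](CCCCCCCCc1ccccc1)C[C@]1(C)[C@@H]([Hg]OC(C)=O)[C@H](C)[C@H](CCO)OO1 | intermediate
22 | 2-[(3S,4S,6R)-4,6-dimethyl-6-[(2R)-2-methyl-10-phenyldecyl]-1,2-dioxan-3-yl]ethan-1-ol | C[C@H](CCCCCCCCc1ccccc1)C[C@]1(C)C[C@H](C)[C@H](CCO)OO1 | intermediate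
23 | 2-[(3S,4S,6R)-4,6-dimethyl-6-[(2R)-2-methyl-10-phenyldecyl]-1,2-dioxan-3-yl]acetic acid | C[C@H](CCCCCCCCc1ccccc1)C[C@]1(C)C[C@H](C)[C@H](CC(=O)O)OO1 | target

Total step count: 12.
Longest linear sequence: 9 steps (steps 1, 2, 3, 4, 7, 9, 10, 11, 12, from pent-3-yn-2-one).

Steps most likely to fail

Step 11 (key step). What may go wrong: closure in the 5-exo sense, reversal of the oxymercuration under the basic hydride conditions with return to the open hydroperoxide, or fragmentation of the β-peroxyalkyl radical during demercuration. The fallback sets out from 20 and separates ring closure from reduction. N-Iodosuccinimide in CH2Cl2 at −20 °C should close the same O1–C6 bond through an iodonium ion, which is polarised even more strongly toward the tertiary carbon and cannot revert under neutral conditions, to give 2-[(3S,4R,5S,6R)-5-iodo-4,6-dimethyl-6-[(2R)-2-methyl-10-phenyldecyl]-1,2-dioxan-3-yl]ethan-1-ol F1 as an isolable iodide that has the same chair-controlled C6 configuration. The C–I bond of F1 is then reduced with Bu3SnH in large excess (Et3B/air initiation, 0 °C), where hydrogen transfer should outrun fragmentation, and the route is rejoined at 22.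

Step 9. What may go wrong: E2 elimination of the β-branched secondary triflate toward the conjugated diene, or ionisation with alkene participation, outrunning the bimolecular substitution at C3. The fallback gives up substitution at C3 and makes the C3 stereocentre by C–C bond formation on a peroxycarbenium ion, while the closure of the O1–C6 bond stays the same. It sets out from mesylate 3, uses the alkylzinc 14 made from 13, and comes back to the route at 23. The allenylzinc 5 generated from 3 is added to monomeric formaldehyde instead of 4, which should give (2S)-2-methylpent-3-yn-1-ol F2 in place of 6. Hydrozirconation–iodination of F2 under the conditions used for 6 proceeds through chlorobis(cyclopentadienyl)[(2E,4S)-5-{[chlorobis(cyclopentadienyl)zirconio]oxy}-4-methylpent-2-en-2-yl]zirconium F3 and should give (2S,3E)-4-iodo-2-methylpent-3-en-1-ol F4 with the same alkene geometry as 8. Negishi coupling of F4 with 14 under the conditions used for 8 should give (2S,3E,6R)-2,4,6-trimethyl-14-phenyltetradec-3-en-1-ol F5 in one operation. Buffered Dess–Martin oxidation of F5 gives (2S,3E,6R)-2,4,6-trimethyl-14-phenyltetradec-3-enal F6 for immediate use, because its α-centre is epimerisable. H2O2–urea with Sc(OTf)3 (cat.) in methanol should convert F6 into (2S,3E,6R)-1-hydroperoxy-1-methoxy-2,4,6-trimethyl-14-phenyltetradec-3-ene F7 as a mixture of both C1 epimers. The Hg(OAc)2/NaBH4 closure of the O1–C6 bond of F7 passes through (acetato)[(4R,5S,6R)-3-methoxy-4,6-dimethyl-6-[(2R)-2-methyl-10-phenyldecyl]-1,2-dioxan-5-yl]mercury F8 as the organomercurial and should give (4S,6R)-3-methoxy-4,6-dimethyl-6-[(2R)-2-methyl-10-phenyldecyl]-1,2-dioxane F9 as both C3 epimers, which converge in the next operation. TMSOTf and 1-methoxy-1-(trimethylsilyloxy)ethene in CH2Cl2 at −78 °C add the acetate unit to the peroxycarbenium ion derived from F9; axial attack on the half-chair with the C4 methyl equatorial should place the new substituent cis to it and give methyl 2-[(3S,4S,6R)-4,6-dimethyl-6-[(2R)-2-methyl-10-phenyldecyl]-1,2-dioxan-3-yl]acetate F10 as the major C3 epimer. LiOH in aqueous THF at 0 °C then converts F10 into 23.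

Step 7. What may go wrong: protonolysis of the alkylzinc by the free hydroxyl and slow transmetalation at the hindered α-methyl vinyl iodide, leaving β-hydride elimination and reduction as the main pathways. The fallback sets out from 13 and changes the organometallic to boron (B-alkyl Suzuki–Miyaura coupling). Iodine–lithium exchange with tBuLi (2 equiv, Et2O, −78 °C) gives [(2S)-2-methyl-10-phenyldecyl]lithium F11 with the same spatial arrangement, the descriptor changing by the priority rules alone. Trapping of F11 with 9-methoxy-9-borabicyclo[3.3.1]nonane gives lithium B-methoxy-B-[(2S)-2-methyl-10-phenyldecyl]-9-borabicyclo[3.3.1]nonane ate complex F12 as a species that is indifferent to the hydroxyl of 8. Coupling of F12 with 8 under PdCl2(dppf), AsPh3 and aqueous K3PO4 in DMF at rt rejoins the route at 15.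

Further compounds
F1 | step 11 | 2-[(3S,4R,5S,6R)-5-iodo-4,6-dimethyl-6-[(2R)-2-methyl-10-phenyldecyl]-1,2-dioxan-3-yl]ethan-1-ol | C[C@H](CCCCCCCCc1ccccc1)C[C@]1(C)[C@@H](I)[C@H](C)[C@H](CCO)OO1
F2 | step 9 | (2S)-2-methylpent-3-yn-1-ol | CC#C[C@H](C)CO
F3 | step 9 | chlorobis(cyclopentadienyl)[(2E,4S)-5-{[chlorobis(cyclopentadienyl)zirconio]oxy}-4-methylpent-2-en-2-yl]zirconium | C/C(=C\[C@H](C)CO[Zr](Cl)(C1C=CC=C1)C1C=CC=C1)[Zr](Cl)(C1C=CC=C1)C1C=CC=C1
F4 | step 9 | (2S,3E)-4-iodo-2-methylpent-3-en-1-ol | I/C(C)=C/[C@H](C)CO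
F5 | step 9 | (2S,3E,6R)-2,4,6-trimethyl-14-phenyltetradec-3-en-1-ol | C[C@H](CCCCCCCCc1ccccc1)C/C(C)=C/[C@H](C)CO
F6 | step 9 | (2S,3E,6R)-2,4,6-trimethyl-14-phenyltetradec-3-enal | C[C@H](CCCCCCCCc1ccccc1)C/C(C)=C/[C@H](C)C=O
F7 | step 9 | (2S,3E,6R)-1-hydroperoxy-1-methoxy-2,4,6-trimethyl-14-phenyltetradec-3-ene | C[C@H](CCCCCCCCc1ccccc1)C/C(C)=C/[C@H](C)C(OC)OO
F8 | step 9 | (acetato)[(4R,5S,6R)-3-methoxy-4,6-dimethyl-6-[(2R)-2-methyl-10-phenyldecyl]-1,2-dioxan-5-yl]mercury | C[C@H](CCCCCCCCc1ccccc1)C[C@]1(C)[C@@H]([Hg]OC(C)=O)[C@H](C)C(OC)OO1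
F9 | step 9 | (4S,6R)-3-methoxy-4,6-dimethyl-6-[(2R)-2-methyl-10-phenyldecyl]-1,2-dioxane | C[C@H](CCCCCCCCc1ccccc1)C[C@]1(C)C[C@H](C)C(OC)OO1
F10 | step 9 | methyl 2-[(3S,4S,6R)-4,6-dimethyl-6-[(2R)-2-methyl-10-phenyldecyl]-1,2-dioxan-3-yl]acetate | C[C@H](CCCCCCCCc1ccccc1)C[C@]1(C)C[C@H](C)[C@H](CC(=O)OC)OO1
F11 | step 7 | [(2S)-2-methyl-10-phenyldecyl]lithium | C[C@H](CCCCCCCCc1ccccc1)C[Li]
F12 | step 7 | lithium B-methoxy-B-[(2S)-2-methyl-10-phenyldecyl]-9-borabicyclo[3.3.1]nonane ate complex | C[C@H](CCCCCCCCc1ccccc1)C[B-]1(OC)C2CCCC1CCC2.[Li+]
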